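**Retrosynthetic overview**

- Numbering: the tridecane chain runs from the benzylic CH2 (C1) to C13. The strategy rests on the five-carbon tether C3–C7 between the acetoxy carbinol C2 and the hydroxy carbinol C8. The only ring, the 3-hydroxy-5-methoxyphenyl ring, is bought intact.
- End game: the target comes from its 4,5-alkyne O-benzyl ether by one hydrogenation. Before that, the C2 hydroxyl is acetylated while C8 still carries a sulfate monoester, which is then hydrolysed.
- Key disconnection: C6–C7 and C3–C4. Propyne (C4–C6), doubly lithiated, joins the primary carbon of an (S)-1,2-cyclic sulfate (C7–C13) through its propargylic carbon, then the terminal carbon of an (S)-aryl epoxide (arene, C1–C3) through its acetylide.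
- Electrophiles: the cyclic sulfate comes from (S)-heptane-1,2-diol (kinetic resolution of racemic 1,2-epoxyheptane). The aryl epoxide comes from the benzylated aryl Grignard reagent and (S)-epichlorohydrin.
- Ring order: no ring of the target is formed. The dioxathiolane and oxirane rings are made only as electrophiles and both are opened in the key step.

Key step: step 6

Assumption: (R,R)-(salen)Co(OAc) (salen = N,N'-bis(3,5-di-tert-butylsalicylidene)-1,2-cyclohexanediamine dianion, acetate of trivalent cobalt) is taken to hydrolyse the (S)-enantiomer of a simple 2-alkyloxirane and to leave the (R)-epoxide. The sense should be confirmed on the diol before it is carried on, and the (S,S)-catalyst would be used if it proved opposite.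

**Route**

Step 1
Reactants: 1 racemic 1,2-epoxyheptane
Product: 2 (S)-heptane-1,2-diol
Conditions: (R,R)-(salen)Co(OAc) (0.5 mol%), H2O (0.45 equiv), THF (minimal), 0 °C to rt; unreacted epoxide distilled off, diol distilled
Reagents that add atoms: water, SMILES O
Why: Jacobsen hydrolytic kinetic resolution: the chiral cobalt–salen complex should deliver water to the terminal carbon of the (S)-epoxide much faster than to its enantiomer, so that with less than half an equivalent of water the diol forms with retention at C2 in high enantiomeric purity, which sets the future C8 stereocenter, and the volatile (R)-epoxide is distilled away.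

Step 2
Reactants: 2 (S)-heptane-1,2-diol
Product: 4 (S)-4-pentyl-1,3,2-dioxathiolane 2,2-dioxide, via cyclic sulfite 3 (not isolated)
Conditions: SOCl2, CH2Cl2, 0 °C to reflux; concentrate; RuCl3·3H2O (cat.), NaIO4 (1.5 equiv), MeCN/CH2Cl2/H2O, 0 °C
Reagents that add atoms: thionyl chloride, SMILES O=S(Cl)Cl; sodium periodate, SMILES [Na+].[O-]I(=O)(=O)=O
Why: Two-stage cyclic sulfate synthesis (sulfite formation, then oxidation at sulfur by RuO4 generated from catalytic RuCl3 and NaIO4): neither stage breaks a C–O bond, so the (S) centre is retained.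

Step 3
Reactants: 5 3-bromo-5-methoxyphenol
Product: 6 1-(benzyloxy)-3-bromo-5-methoxybenzene
Conditions: BnBr, K2CO3, DMF, rt
Reagents that add atoms: benzyl bromide, SMILES BrCc1ccccc1
Why: Williamson ether synthesis on the only acidic hydroxyl; the benzyl ether masks the phenol against the organometallic steps and is removed in the final hydrogenation.

Step 4
Reactants: 6 1-(benzyloxy)-3-bromo-5-methoxybenzene; 7 (S)-epichlorohydrin
Product: 9 (S)-1-[3-(benzyloxy)-5-methoxyphenyl]-3-chloropropan-2-ol, via arylmagnesium bromide 8 (not isolated)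
Conditions: Mg turnings, I2 (crystal), THF, reflux; then CuI (10 mol%), 7 (1.2 equiv), THF, −40 to 0 °C; aq NH4Cl
Reagents that add atoms: none
Why: Copper-catalysed Grignard opening of an epoxide: the aryl cuprate formed in situ should attack the unsubstituted oxirane carbon of epichlorohydrin in preference to the C–Cl carbon at low temperature, so the stereocenter (future C2, taken from the chiral pool) is not touched.

Step 5
Reactants: 9 (S)-1-[3-(benzyloxy)-5-methoxyphenyl]-3-chloropropan-2-ol
Product: 10 (S)-2-[3-(benzyloxy)-5-methoxybenzyl]oxirane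
Conditions: NaOH (aq, 2 M), THF, 0 °C to rt
Reagents that add atoms: none
Why: Intramolecular Williamson reaction (halohydrin to epoxide): the alkoxide displaces the primary chloride, the carbinol carbon keeps its configuration and the descriptor stays (S).

Step 6
Reactants: 11 propyne; 4 (S)-4-pentyl-1,3,2-dioxathiolane 2,2-dioxide; 10 (S)-2-[3-(benzyloxy)-5-methoxybenzyl]oxirane
Product: 14 lithium (2S,8S)-1-[3-(benzyloxy)-5-methoxyphenyl]-2-hydroxytridec-4-yn-8-yl sulfate, via 1,3-dilithiopropyne 12 (not isolated), via dilithium acetylide sulfate 13 (not isolated)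
Conditions: 11 (1.1 equiv), n-BuLi (2.2 equiv), TMEDA (1.1 equiv), Et2O/hexane, −78 to 0 °C; THF, −78 °C, 4 (1.0 equiv) added slowly, to −40 °C; −78 °C, BF3·OEt2 (3.5 equiv), then 10 (1.2 equiv) in THF; H2O, aq LiCl, extraction with EtOAc/n-BuOH, crude salt used directly
Reagents that add atoms: n-butyllithium, SMILES [Li]CCCC (supplies the lithium counter-ion)
Why: Proposed new method: double deprotonation of propyne gives 1,3-dilithiopropyne, whose sp3 (propargylic) carbanion is far more nucleophilic than its acetylide end and should open the cyclic sulfate by SN2 at the unhindered primary carbon at −78 °C (C6–C7 bond); the closest known reactions are the propargylic alkylation of this dianion by alkyl halides and epoxides and the opening of 1,2-cyclic sulfates by organolithium carbanions. The ring oxygen at C8 is released as a secondary alkyl sulfate monoanion, a poor leaving group that is not displaced again, so C8 stays masked with its configuration intact. The surviving lithium acetylide is then activated with BF3·OEt2 (Yamaguchi–Hirao alkynylation) and should attack the terminal carbon of the epoxide (C3–C4 bond), giving the free C2 hydroxyl after aqueous work-up. No ring is closed and no stereocenter is created: C8 and C2 come unchanged from 4 and 10 because both substitutions take place at CH2 groups. The step needs site selectivity within the dianion and terminal attack on both electrophiles; the first is secured by the reactivity gap between the two carbanion sites and by slow addition of 4 to the dianion at low temperature, so that the acetylide never meets free sulfate, the second by the steric bias of the monosubstituted electrophiles. BF3·OEt2 is charged in excess because TMEDA and the sulfate anion bind part of it.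

Step 7
Reactants: 14 lithium (2S,8S)-1-[3-(benzyloxy)-5-methoxyphenyl]-2-hydroxytridec-4-yn-8-yl sulfate
Product: 15 lithium (2S,8S)-2-acetoxy-1-[3-(benzyloxy)-5-methoxyphenyl]tridec-4-yn-8-yl sulfate
Conditions: Ac2O, pyridine, DMAP (cat.), CH2Cl2, rt; evaporation with toluene to remove pyridine
Reagents that add atoms: acetic anhydride, SMILES CC(=O)OC(C)=O
Why: DMAP-catalysed acylation of the only free hydroxyl (C2); the sulfate monoester anion at C8 cannot be acylated permanently, which is what differentiates the two carbinols.

Step 8
Reactants: 15 lithium (2S,8S)-2-acetoxy-1-[3-(benzyloxy)-5-methoxyphenyl]tridec-4-yn-8-yl sulfate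
Product: 16 (2S,8S)-1-[3-(benzyloxy)-5-methoxyphenyl]-8-hydroxytridec-4-yn-2-yl acetate
Conditions: conc. H2SO4 (cat.), H2O (1–2 equiv), THF, rt; aq NaHCO3
Reagents that add atoms: none
Why: Acid-catalysed hydrolysis of a sulfate monoester, the usual second stage of cyclic sulfate opening: cleavage occurs at the S–O bond, so C8 keeps its configuration, and the small amount of acid and water in THF at room temperature should leave the secondary acetate, the alkyne and the benzyl ether untouched.

Step 9
Reactants: 16 (2S,8S)-1-[3-(benzyloxy)-5-methoxyphenyl]-8-hydroxytridec-4-yn-2-yl acetate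
Product: 17 (2R,8S)-8-hydroxy-1-(3-hydroxy-5-methoxyphenyl)tridecan-2-yl acetate
Conditions: H2 (1 atm), 10% Pd/C, EtOAc/EtOH, rt
Reagents that add atoms: none
Why: Heterogeneous catalytic hydrogenation with O-benzyl hydrogenolysis: the alkyne is saturated to the C3–C7 pentamethylene and the phenol is released in one operation, while neither carbinol carbon is benzylic or propargylic, so no C–O bond at a stereocenter is cleaved.

Remark on descriptors: C2 is (S) in 14–16 and (R) in 17 with the same spatial arrangement. The propargylic branch C3 outranks the benzylic branch C1 while the triple bond is present, and the order reverses on saturation.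

**Compound list**

1 | racemic 1,2-epoxyheptane (2-pentyloxirane) | CCCCCC1CO1 | starting material
2 | (S)-heptane-1,2-diol | CCCCC[C@H](O)CO | intermediate
3 | (4S)-4-pentyl-1,3,2-dioxathiolane 2-oxide (cyclic sulfite, both epimers at sulfur) | CCCCC[C@H]1COS(=O)O1 | intermediate
4 | (S)-4-pentyl-1,3,2-dioxathiolane 2,2-dioxide | CCCCC[C@H]1COS(=O)(=O)O1 | intermediate
5 | 3-bromo-5-methoxyphenol | COc1cc(O)cc(Br)c1 | starting material
6 | 1-(benzyloxy)-3-bromo-5-methoxybenzene | COc1cc(OCc2ccccc2)cc(Br)c1 | intermediate
7 | (S)-epichlorohydrin | ClC[C@@H]1CO1 | starting material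
8 | [3-(benzyloxy)-5-methoxyphenyl]magnesium bromide | COc1cc(OCc2ccccc2)cc([Mg]Br)c1 | intermediate
9 | (S)-1-[3-(benzyloxy)-5-methoxyphenyl]-3-chloropropan-2-ol | ClC[C@@H](O)Cc1cc(OCc2ccccc2)cc(OC)c1 | intermediate
10 | (S)-2-[3-(benzyloxy)-5-methoxybenzyl]oxirane | C1[C@H](Cc2cc(OCc3ccccc3)cc(OC)c2)O1 | intermediate
11 | propyne | CC#C | starting material
12 | 1,3-dilithiopropyne | [Li]CC#C[Li] | intermediate
13 | lithium (S)-1-lithiodec-1-yn-5-yl sulfate | CCCCC[C@H](OS(=O)(=O)[O-])CCC#C[Li].[Li+] | intermediate
14 | lithium (2S,8S)-1-[3-(benzyloxy)-5-methoxyphenyl]-2-hydroxytridec-4-yn-8-yl sulfate | CCCCC[C@H](OS(=O)(=O)[O-])CCC#CC[C@H](Cc1cc(OCc2ccccc2)cc(OC)c1)O.[Li+] | intermediate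
15 | lithium (2S,8S)-2-acetoxy-1-[3-(benzyloxy)-5-methoxyphenyl]tridec-4-yn-8-yl sulfate | CCCCC[C@H](OS(=O)(=O)[O-])CCC#CC[C@H](Cc1cc(OCc2ccccc2)cc(OC)c1)OC(C)=O.[Li+] | intermediate
16 | (2S,8S)-1-[3-(benzyloxy)-5-methoxyphenyl]-8-hydroxytridec-4-yn-2-yl acetate | CCCCC[C@H](O)CCC#CC[C@H](Cc1cc(OCc2ccccc2)cc(OC)c1)OC(C)=O | intermediate
17 | (2R,8S)-8-hydroxy-1-(3-hydroxy-5-methoxyphenyl)tridecan-2-yl acetate (CNP0415796.1) | CCCCC[C@H](O)CCCCC[C@H](Cc1cc(O)cc(OC)c1)OC(C)=O | target

**Step count**

Total steps: 9. Longest linear sequence: 7 (steps 3, 4, 5, 6, 7, 8, 9).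

**Steps most likely to fail**

Step 6 (three-component coupling). What may go wrong: base-induced elimination or a second alkylation of the cyclic sulfate, precipitation of the dilithium acetylide sulfate before the second stage, or sequestration of BF3 so that the epoxide is not opened. The fallback uses known chemistry only, with an epoxide in place of the cyclic sulfate and a silyl ether in place of the sulfate. It sets out from 2 (with 10 and 11) and comes back at 16. Diol 2 is tosylated at the primary hydroxyl (TsCl, Bu2SnO cat., Et3N, CH2Cl2) to (S)-2-hydroxyheptyl 4-methylbenzenesulfonate F1 and closed with K2CO3 in MeOH to (S)-1,2-epoxyheptane F2. 1,3-Dilithiopropyne 12 opens F2 at its terminal carbon through the propargylic carbon and gives, after protonation, (S)-dec-1-yn-5-ol F3. Silylation (TBSCl, imidazole, DMF) gives tert-butyl[(S)-dec-1-yn-5-yloxy]dimethylsilane F4. Lithiation (n-BuLi, THF, −78 °C) and BF3·OEt2-promoted opening of 10 give (2S,8S)-1-[3-(benzyloxy)-5-methoxyphenyl]-8-[(tert-butyldimethylsilyl)oxy]tridec-4-yn-2-ol F5. Acetylation (Ac2O, pyridine, DMAP) gives (2S,8S)-1-[3-(benzyloxy)-5-methoxyphenyl]-8-[(tert-butyldimethylsilyl)oxy]tridec-4-yn-2-yl acetate F6, and HF·pyridine in THF removes the silyl group to give 16.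

Step 8 (desulfation beside the acetate). What may go wrong: acid-promoted loss of the C2 acetate, incomplete S–O cleavage of the secondary sulfate, or losses through emulsions of the amphiphilic salt. The fallback removes the sulfate before any ester is present. It sets out from 4 (with 11) and comes back at 16. The one-pot sequence is stopped after its first stage and 13 is protonated to lithium (S)-dec-1-yn-5-yl sulfate F7. This is hydrolysed without restraint (20% aq H2SO4/Et2O, rt) to (S)-dec-1-yn-5-ol F3. F3 is then carried as above through tert-butyl[(S)-dec-1-yn-5-yloxy]dimethylsilane F4, the coupled alcohol (2S,8S)-1-[3-(benzyloxy)-5-methoxyphenyl]-8-[(tert-butyldimethylsilyl)oxy]tridec-4-yn-2-ol F5 and its acetate F6 to 16.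

Step 4 (aryl Grignard opening of epichlorohydrin). What may go wrong: opening of the oxirane by halide in competition with the cuprate, homocoupling during Grignard formation, or erosion of enantiomeric purity by reversible chloride opening. The fallback builds the epoxide on an allyl arene and resolves it. It sets out from 6 and comes back at 10. Suzuki–Miyaura coupling of 6 with allylboronic acid pinacol ester (Pd(PPh3)4, CsF, THF, reflux) gives 1-allyl-3-(benzyloxy)-5-methoxybenzene F8. Prilezhaev epoxidation (mCPBA, CH2Cl2) gives racemic 2-[3-(benzyloxy)-5-methoxybenzyl]oxirane F9. Hydrolytic kinetic resolution with (S,S)-(salen)Co(OAc) and H2O (0.55 equiv) hydrolyses the (R)-enantiomer and leaves 10, which is separated from the diol by chromatography.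

**Further compounds**

F1 | step 6 | (S)-2-hydroxyheptyl 4-methylbenzenesulfonate | CCCCC[C@H](O)COS(=O)(=O)c1ccc(C)cc1
F2 | step 6 | (S)-1,2-epoxyheptane | CCCCC[C@H]1CO1
F3 | step 6 | (S)-dec-1-yn-5-ol | CCCCC[C@H](O)CCC#C
F4 | step 6 | tert-butyl[(S)-dec-1-yn-5-yloxy]dimethylsilane | CCCCC[C@H](O[Si](C)(C)C(C)(C)C)CCC#C
F5 | step 6 | (2S,8S)-1-[3-(benzyloxy)-5-methoxyphenyl]-8-[(tert-butyldimethylsilyl)oxy]tridec-4-yn-2-ol | CCCCC[C@H](O[Si](C)(C)C(C)(C)C)CCC#CC[C@H](Cc1cc(OCc2ccccc2)cc(OC)c1)O
F6 | step 6 | (2S,8S)-1-[3-(benzyloxy)-5-methoxyphenyl]-8-[(tert-butyldimethylsilyl)oxy]tridec-4-yn-2-yl acetate | CCCCC[C@H](O[Si](C)(C)C(C)(C)C)CCC#CC[C@H](Cc1cc(OCc2ccccc2)cc(OC)c1)OC(C)=O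
F7 | step 8 | lithium (S)-dec-1-yn-5-yl sulfate | CCCCC[C@H](OS(=O)(=O)[O-])CCC#C.[Li+]
F8 | step 4 | 1-allyl-3-(benzyloxy)-5-methoxybenzene | C=CCc1cc(OCc2ccccc2)cc(OC)c1
F9 | step 4 | racemic 2-[3-(benzyloxy)-5-methoxybenzyl]oxirane | C1C(Cc2cc(OCc3ccccc3)cc(OC)c2)O1
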